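The numbers were drawn at random within sensible limits; the run is a simulation.

Start with the target: it forms through free catalyst, and free catalyst decays on a clock of its own. So count how many substrate lifetimes fit into one catalyst lifetime.

common to all: substrate 20 mM; free catalyst 3.0 mM; time 30 s

| charge | temperature |
|---|---|
| amber | 80 °C |
| ochre | 60 °C |
| green | 100 °C |

    target → over-reaction product (k1 = 2.1 × 10⁻⁴ s⁻¹, Ea1 = 103 kJ mol⁻¹)
    substrate + free catalyst → free catalyst + target (k2 = 60 L mol⁻¹ s⁻¹, Ea2 = 54.0 kJ mol⁻¹)
    substrate ⇌ other conformer (K3 = 0.14, k3 = 3.6 s⁻¹, Ea3 = 73.0 kJ mol⁻¹, ΔH3 = −13.0 kJ mol⁻¹)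
    free catalyst + other conformer → free catalyst + isomer of the product A (k4 = 26 L mol⁻¹ s⁻¹, Ea4 = 38.0 kJ mol⁻¹)
    target ⇌ isomer of the product B (K5 = 0.23, k5 = 0.27 s⁻¹, Ea5 = 79.0 kJ mol⁻¹, ΔH5 = −62.0 kJ mol⁻¹)
    free catalyst → spent catalyst (k6 = 0.17 s⁻¹, Ea6 = 87.0 kJ mol⁻¹)
    (constants at 60 °C)

- at 60 °C the constants are as listed, elsewhere as the activation energies and enthalpies make them
- in a conversion other conformer counts as not yet reacted

- which flask leads in amount of target, in percent of the substrate charged ("all alike" within 1.5 percentage points) (amber / ochre / green / all alike)
- how much target is there at the end, in percent of the substrate charged: amber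
- how much target is there at the end, in percent of the substrate charged: ochre
- how much target is there at the end, in percent of the substrate charged: green

Reckon ochre first; this estimate is my own. Substrate and other conformer relax with a half-life of 0.0236 s, much shorter than the catalyst lifetime of 5.88 s. Treat them as one pool (a rapid pre-equilibrium) in which substrate holds 87.7%. Neglect the route to isomer of the product A, which carries 0.0607 of the flow through the catalytic step. Under the full charge, the pool's lifetime is

τ = (1 + 0.14) / (60 L mol⁻¹ s⁻¹ × c(free catalyst)) = 6.33 s

Target and isomer of the product B relax in 0.693 s, and target keeps 81.3% of the two. So, once these two have relaxed, the ochre curve climbs with a slope of about 0.128 s⁻¹ as a fraction of the charge.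

The knee lies near the catalyst lifetime, where target stands at 36.1% of the charge by this estimate. Beyond it the curve flattens. The time integral of the catalyst is its charge times its lifetime, which gives:

budget = catalyst lifetime / τ = 0.929

Call this the catalyst budget: the pool lifetimes one catalyst charge can pay for, so the pool left is exp(−budget), here 39.5%. Over-reaction draws on target with a lifetime of 79.4 min, much longer than the 30 s of the ochre run. The ochre level is

(1 − exp(−budget)) / (1 + K) × exp(−t / over-reaction lifetime) = 48.9%

Heat shrinks the budget, since catalyst decay has the higher activation energy, by 33.0 kJ mol⁻¹. With the same formula: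

amber: budget 0.487, K 0.0647, over-reaction lifetime 580 s, target 34.4%

green: budget 0.272, K 0.0209, over-reaction lifetime 88.4 s, target 16.6%

My reckoning puts ochre in the lead.

The forecast also names ochre, with 34.3% for amber (32.5% to 36%), 47.7% for ochre (45.5% to 50%) and 16.8% for green (15.5% to 18%). Its ground is that “Catalyst death has the higher activation energy than the productive step”. Its ochre figure stands a little lower than mine.

The simulation gives ochre in the lead, with target at 34.3% in amber, 47.7% in ochre and 16.7% in green. Each value falls inside the forecast's range.

The ochre flask has nearly stopped consuming substrate: free catalyst reads 0.610% of its charge at the asked time, and substrate reads 32.9% then and 32.7% at 300 s. Substrate and other conformer together read 37.6%, against exp(−budget) of 39.5%. Target is not at rest. Stretch the over-reaction lifetime by 1 + K and carry target on to 300 s: ochre comes to 45.5%, and the simulation reads 45.7%. Green comes to 0.842%, and the simulation reads 0.842%.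

Take the same flask as ochre at 85 °C: its budget is 0.419, so the pool left should be 65.8%. The simulation leaves 65.0% in substrate and other conformer together, with target at 30.0%.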